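Ring A is cut at C5–C6. It carries oxygen at C7 and C8a and the acyl carbon C4 on C4a, and its only oxygen-free ring carbon, C5, lies next to the prenylated C6, so it is a folded keto aldehyde. One aldol condensation of the C6 methylene onto a C5 formyl group, with loss of water and enolisation of C7, closes and aromatises ring A with the prenyl group already in place; C8 could reach C5 only through a four-membered ring. The precursor is the (S)-2-aryl-2,3-dihydropyran-4-one with the formyl group on C4a and the 6-methyl-2-oxohept-5-enyl chain on C8a, its C7 ketone kept as a dioxolane until just before.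

Key step: step 11

Remark: flavanone numbering (O1, C2, C3, C4, C4a, C5 to C8, C8a) is used for the corresponding atoms of every intermediate; compound 17 is not stored but taken crude into step 11.

Step 1
Reactants: 1 4-hydroxybenzaldehyde; 2 3-chloro-3-methylbut-1-yne
Product: 3 4-[(2-methylbut-3-yn-2-yl)oxy]benzaldehyde
Conditions: K2CO3, KI, CuI (cat.), acetone, 56 °C
Reagents that add atoms: none
Why: Copper-assisted O-alkylation of the phenoxide by the tertiary propargylic chloride should give the aryl 1,1-dimethylpropargyl ether that the chromene-forming Claisen rearrangement needs.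

Step 2
Reactants: 3 4-[(2-methylbut-3-yn-2-yl)oxy]benzaldehyde
Product: 4 2,2-dimethyl-2H-chromene-6-carbaldehyde
Conditions: PhNEt2, 190 °C
Reagents that add atoms: none
Why: Aromatic propargyl Claisen rearrangement to the ortho-allenyl phenol, 1,5-hydrogen shift and 6π oxa-electrocyclisation should give the 2,2-dimethylchromene, and only one isomer can form because both ortho positions are equivalent.

Step 3
Reactants: 4 2,2-dimethyl-2H-chromene-6-carbaldehyde; 5 acetone
Product: 6 (S)-4-(2,2-dimethyl-2H-chromen-6-yl)-4-hydroxybutan-2-one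
Conditions: (R)-N-[(R)-2-hydroxy-1,2,2-triphenylethyl]pyrrolidine-2-carboxamide (10 mol%), acetone (excess), brine, −5 °C
Reagents that add atoms: none
Why: In this enamine-mediated direct asymmetric aldol addition the amide N–H and hydroxyl of the D-proline-derived catalyst should hold the aldehyde so that the acetone enamine attacks its Si face and sets C2 as S (the L-series catalysts are known to give the R aldols of aryl aldehydes), while the cold aqueous medium limits dehydration and retro-aldol.

Step 4
Reactants: 6 (S)-4-(2,2-dimethyl-2H-chromen-6-yl)-4-hydroxybutan-2-one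
Product: 7 (S)-4-(2,2-dimethyl-2H-chromen-6-yl)-4-[(triethylsilyl)oxy]butan-2-one
Conditions: Et3SiCl, imidazole, CH2Cl2, 0 °C
Reagents that add atoms: chlorotriethylsilane, CC[Si](CC)(CC)Cl
Why: Silylation of the secondary alcohol is needed because a free aldolate next to the ketone acylated in step 7 could undergo retro-aldol cleavage and lose the C2 configuration, and a triethylsilyl ether comes off later under mild acid.

Step 5
Reactants: 8 N-methoxy-N-methyl-3-oxobutanamide; 9 1-bromo-3-methylbut-2-ene
Product: 10 N-methoxy-N,7-dimethyl-3-oxooct-6-enamide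
Conditions: LDA (2.1 equiv), THF, −78 → 0 °C; 9, 0 °C; AcOH
Reagents that add atoms: none
Why: In this γ-alkylation of a β-keto amide dianion the more basic terminal carbanion should react with the primary allylic bromide in an SN2 reaction and so place the prenyl group on the future C6.

Step 6
Reactants: 10 N-methoxy-N,7-dimethyl-3-oxooct-6-enamide
Product: 11 N-methoxy-N-methyl-2-[2-(4-methylpent-3-en-1-yl)-1,3-dioxolan-2-yl]acetamide
Conditions: HOCH2CH2OH, p-TsOH·H2O (cat.), PhH, 80 °C, Dean–Stark trap
Reagents that add atoms: ethylene glycol, OCCO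
Why: Acid-catalysed ketalisation with azeotropic removal of water masks the future C7 ketone, so that C8 is neither acidic nor nucleophilic during enolate acylation, iodination and formylation, while the N-methoxy-N-methylamide and the trisubstituted alkene should be unaffected.

Step 7
Reactants: 7 (S)-4-(2,2-dimethyl-2H-chromen-6-yl)-4-[(triethylsilyl)oxy]butan-2-one; 11 N-methoxy-N-methyl-2-[2-(4-methylpent-3-en-1-yl)-1,3-dioxolan-2-yl]acetamide
Product: 14 (S)-2-(2,2-dimethyl-2H-chromen-6-yl)-6-{[2-(4-methylpent-3-en-1-yl)-1,3-dioxolan-2-yl]methyl}-2,3-dihydro-4H-pyran-4-one, via silyl diketone 12 (not isolated), via hydroxy diketone 13 (not isolated)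
Conditions: LDA (1.1 equiv), THF, −78 °C; 11, −78 → 0 °C; AcOH (2 equiv); then HF·pyridine (excess), 0 → 25 °C
Reagents that add atoms: none
Why: Kinetic deprotonation of the methyl ketone at its methyl group (future C4a), Claisen-type C-acylation by the N-methoxy-N-methylamide through a chelated tetrahedral adduct that prevents double addition, acidic fluoride removal of the silyl group and cyclodehydration, in which the C2 hydroxyl can reach only the C8a carbonyl through a six-membered ring, should give the vinylogous ester without touching the C2–O or C2–H bond.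

Step 8
Reactants: 14 (S)-2-(2,2-dimethyl-2H-chromen-6-yl)-6-{[2-(4-methylpent-3-en-1-yl)-1,3-dioxolan-2-yl]methyl}-2,3-dihydro-4H-pyran-4-one
Product: 15 (S)-2-(2,2-dimethyl-2H-chromen-6-yl)-5-iodo-6-{[2-(4-methylpent-3-en-1-yl)-1,3-dioxolan-2-yl]methyl}-2,3-dihydro-4H-pyran-4-one
Conditions: N-iodosuccinimide (1.1 equiv), CH2Cl2, 0 → 25 °C, dark
Reagents that add atoms: N-iodosuccinimide, O=C1CCC(=O)N1I
Why: In this electrophilic α-iodination of a vinylogous ester C4a is the nucleophilic β-carbon of the ring enol ether, C8 is inert thanks to the ketal, and the side-chain and chromene double bonds have no nucleophile at hand to trap an iodonium ion.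

Step 9
Reactants: 15 (S)-2-(2,2-dimethyl-2H-chromen-6-yl)-5-iodo-6-{[2-(4-methylpent-3-en-1-yl)-1,3-dioxolan-2-yl]methyl}-2,3-dihydro-4H-pyran-4-one
Product: 16 (S)-2-(2,2-dimethyl-2H-chromen-6-yl)-6-{[2-(4-methylpent-3-en-1-yl)-1,3-dioxolan-2-yl]methyl}-4-oxo-3,4-dihydro-2H-pyran-5-carbaldehyde
Conditions: Pd(PPh3)4 (5 mol%), CO (3 atm), Bu3SnH (1.1 equiv, slow addition), PhMe, 50 °C
Reagents that add atoms: carbon monoxide, [C-]#[O+]
Why: Palladium-catalysed reductive carbonylation (formylation) of a vinyl iodide, by oxidative addition to zerovalent palladium, CO insertion, hydride transfer from tin and reductive elimination, should put C5 on C4a at the aldehyde level under neutral conditions that leave the ketal, the alkenes and C2 alone.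

Step 10
Reactants: 16 (S)-2-(2,2-dimethyl-2H-chromen-6-yl)-6-{[2-(4-methylpent-3-en-1-yl)-1,3-dioxolan-2-yl]methyl}-4-oxo-3,4-dihydro-2H-pyran-5-carbaldehyde
Product: 17 (S)-2-(2,2-dimethyl-2H-chromen-6-yl)-6-(6-methyl-2-oxohept-5-en-1-yl)-4-oxo-3,4-dihydro-2H-pyran-5-carbaldehyde
Conditions: Ce(OSO2CF3)3 (0.3 equiv), MeNO2 saturated with H2O, 25 °C; crude product used at once
Reagents that add atoms: water, O
Why: Lewis-acid-catalysed hydrolysis of the dioxolane at almost neutral pH should free the C7 ketone without exposing the formyl vinylogous ester to base (β-elimination of O1 after deprotonation at C3) or to strong protic acid (ionisation of the benzylic C2–O1 bond).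

Step 11
Reactants: 17 (S)-2-(2,2-dimethyl-2H-chromen-6-yl)-6-(6-methyl-2-oxohept-5-en-1-yl)-4-oxo-3,4-dihydro-2H-pyran-5-carbaldehyde
Product: 18 dinklagin A, (S)-2-(2,2-dimethyl-2H-chromen-6-yl)-7-hydroxy-6-(3-methylbut-2-en-1-yl)-2,3-dihydro-4H-chromen-4-one
Conditions: dibenzylammonium trifluoroacetate (0.5 equiv), PhMe (0.01 M), 40 °C
Reagents that add atoms: none
Why: The ammonium salt should enolise the C7 ketone reversibly on both sides and activate the C5 formyl group (as its conjugate acid or as a transient dibenzyliminium ion); the C6 enol attacks C5, water (or the amine) is lost across C5–C6, and the cyclohexadienone tautomerises at once to the C7 phenol, which makes the sequence irreversible. The closest known reactions are the buffer- or base-induced cyclisations of o-(2-oxoalkyl)benzaldehydes to 2-naphthols, of 2-alkylpyrylium pseudobases to phenols and of poly-β-carbonyl chains to resorcinols (intramolecular aldol condensation with aromatisation). Ring A closes in a 6-(enolendo)-exo-trig mode, the C4a=C8a double bond of the pyranone holding C5 and C8 cis. No stereocentre is formed (the C5 carbinol is lost) and C2 is only carried through, which is why a weakly acidic salt of a hindered secondary amine is chosen: it should not deprotonate C3, and the hindered amine cannot condense with the C7 ketone (which would end in an arylamine) nor bridge C5 and C7 to a pyridine as ammonia or a primary amine would. The selectivity needed is C6 over the more acidic C8 as nucleophile and C5 over C4 as electrophile; geometry secures both, since C8 could only close a four-membered ring onto C5 and C4 is trans to C8 across C4a=C8a, so enolisation toward C8 is reversible and harmless.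

Compound list
1 | 4-hydroxybenzaldehyde | O=Cc1ccc(O)cc1 | starting material
2 | 3-chloro-3-methylbut-1-yne | C#CC(C)(C)Cl | starting material
3 | 4-[(2-methylbut-3-yn-2-yl)oxy]benzaldehyde | O=Cc1ccc(OC(C)(C)C#C)cc1 | intermediate
4 | 2,2-dimethyl-2H-chromene-6-carbaldehyde | O=Cc1ccc2c(c1)C=CC(C)(C)O2 | intermediate
5 | acetone | CC(C)=O | starting material
6 | (S)-4-(2,2-dimethyl-2H-chromen-6-yl)-4-hydroxybutan-2-one | CC(=O)C[C@H](O)c1ccc2c(c1)C=CC(C)(C)O2 | intermediate
7 | (S)-4-(2,2-dimethyl-2H-chromen-6-yl)-4-[(triethylsilyl)oxy]butan-2-one | CC(=O)C[C@H](O[Si](CC)(CC)CC)c1ccc2c(c1)C=CC(C)(C)O2 | intermediate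
8 | N-methoxy-N-methyl-3-oxobutanamide | CC(=O)CC(=O)N(C)OC | starting material
9 | 1-bromo-3-methylbut-2-ene | CC(C)=CCBr | starting material
10 | N-methoxy-N,7-dimethyl-3-oxooct-6-enamide | CC(C)=CCCC(=O)CC(=O)N(C)OC | intermediate
11 | N-methoxy-N-methyl-2-[2-(4-methylpent-3-en-1-yl)-1,3-dioxolan-2-yl]acetamide | CC(C)=CCCC1(CC(=O)N(C)OC)OCCO1 | intermediate
12 | (S)-1-(2,2-dimethyl-2H-chromen-6-yl)-6-[2-(4-methylpent-3-en-1-yl)-1,3-dioxolan-2-yl]-1-[(triethylsilyl)oxy]hexane-3,5-dione | CC(C)=CCCC1(CC(=O)CC(=O)C[C@H](O[Si](CC)(CC)CC)c2ccc3c(c2)C=CC(C)(C)O3)OCCO1 | intermediate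
13 | (S)-1-(2,2-dimethyl-2H-chromen-6-yl)-1-hydroxy-6-[2-(4-methylpent-3-en-1-yl)-1,3-dioxolan-2-yl]hexane-3,5-dione | CC(C)=CCCC1(CC(=O)CC(=O)C[C@H](O)c2ccc3c(c2)C=CC(C)(C)O3)OCCO1 | intermediate
14 | (S)-2-(2,2-dimethyl-2H-chromen-6-yl)-6-{[2-(4-methylpent-3-en-1-yl)-1,3-dioxolan-2-yl]methyl}-2,3-dihydro-4H-pyran-4-one | CC(C)=CCCC1(CC2=CC(=O)C[C@@H](c3ccc4c(c3)C=CC(C)(C)O4)O2)OCCO1 | intermediate
15 | (S)-2-(2,2-dimethyl-2H-chromen-6-yl)-5-iodo-6-{[2-(4-methylpent-3-en-1-yl)-1,3-dioxolan-2-yl]methyl}-2,3-dihydro-4H-pyran-4-one | CC(C)=CCCC1(CC2=C(I)C(=O)C[C@@H](c3ccc4c(c3)C=CC(C)(C)O4)O2)OCCO1 | intermediate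
16 | (S)-2-(2,2-dimethyl-2H-chromen-6-yl)-6-{[2-(4-methylpent-3-en-1-yl)-1,3-dioxolan-2-yl]methyl}-4-oxo-3,4-dihydro-2H-pyran-5-carbaldehyde | CC(C)=CCCC1(CC2=C(C=O)C(=O)C[C@@H](c3ccc4c(c3)C=CC(C)(C)O4)O2)OCCO1 | intermediate
17 | (S)-2-(2,2-dimethyl-2H-chromen-6-yl)-6-(6-methyl-2-oxohept-5-en-1-yl)-4-oxo-3,4-dihydro-2H-pyran-5-carbaldehyde | CC(C)=CCCC(=O)CC1=C(C=O)C(=O)C[C@@H](c2ccc3c(c2)C=CC(C)(C)O3)O1 | intermediate
18 | dinklagin A, (S)-2-(2,2-dimethyl-2H-chromen-6-yl)-7-hydroxy-6-(3-methylbut-2-en-1-yl)-2,3-dihydro-4H-chromen-4-one | CC(C)=CCc1cc2c(cc1O)O[C@H](c1ccc3c(c1)C=CC(C)(C)O3)CC2=O | target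

Total step count: 11. Longest linear sequence: 9 steps (steps 1, 2, 3, 4, 7, 8, 9, 10, 11).

Steps most likely to fail

Step 11. Deprotonation at C3 with β-elimination of O1 (retro-oxa-Michael opening of ring C) may run as fast as the aldol closure and erode the configuration at C2, and capture of C5 or C8a by the amine may divert material. The fallback uses the ring opening on purpose and sets C2 afterwards. From 17, KOH in MeOH–H2O at 25 °C should open ring C and aromatise ring A to the achiral chalcone (E)-1-[2,4-dihydroxy-5-(3-methylbut-2-en-1-yl)phenyl]-3-(2,2-dimethyl-2H-chromen-6-yl)prop-2-en-1-one F1, which is stable as its phenolate and is freed by careful acidification. A catalytic enantioselective intramolecular oxa-Michael addition of this 2'-hydroxychalcone (quinine- or quinidine-derived bifunctional thiourea, whichever leads to the 2S flavanone, PhMe, 25 °C, or chalcone isomerase) would then close ring C under catalyst control and return to 18. This cyclisation is known for 2'-hydroxychalcones, but its selectivity on a simple chalcone is the weak point of the fallback.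

Step 10. The dioxolane, deactivated by the neighbouring vinylogous ester, may hydrolyse only at an acidity at which the freed keto aldehyde closes through the C7 enol oxygen onto C5 and the resulting oxonium ion loses the benzylic C2–O1 bond. The fallback reverses the order of unmasking and formylation. From 15, PPTS in wet acetone at 50 °C should remove the ketal while no formyl group is present and give (S)-2-(2,2-dimethyl-2H-chromen-6-yl)-5-iodo-6-(6-methyl-2-oxohept-5-en-1-yl)-2,3-dihydro-4H-pyran-4-one F3. The reductive carbonylation of step 9 applied to F3 would then deliver 17 in a neutral medium, provided hydride transfer outruns capture of the acylpalladium by the C7 enol.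

Step 9. Hydride transfer from tin to the hindered, electron-poor vinylpalladium iodide before CO insertion would give hydrodeiodination back to 14. The fallback brings in C5 at the alcohol level by a coupling that uses no hydride. From 15, Stille coupling with (tributylstannyl)methanol (Pd(PPh3)4, dioxane, 90 °C) should give (S)-2-(2,2-dimethyl-2H-chromen-6-yl)-5-(hydroxymethyl)-6-{[2-(4-methylpent-3-en-1-yl)-1,3-dioxolan-2-yl]methyl}-2,3-dihydro-4H-pyran-4-one F2, and MnO2 (CH2Cl2, 25 °C) would oxidise this allylic alcohol to 16.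

Further compounds
F1 | step 11 | (E)-1-[2,4-dihydroxy-5-(3-methylbut-2-en-1-yl)phenyl]-3-(2,2-dimethyl-2H-chromen-6-yl)prop-2-en-1-one | CC(C)=CCc1cc(C(=O)/C=C/c2ccc3c(c2)C=CC(C)(C)O3)c(O)cc1O
F2 | step 9 | (S)-2-(2,2-dimethyl-2H-chromen-6-yl)-5-(hydroxymethyl)-6-{[2-(4-methylpent-3-en-1-yl)-1,3-dioxolan-2-yl]methyl}-2,3-dihydro-4H-pyran-4-one | CC(C)=CCCC1(CC2=C(CO)C(=O)C[C@@H](c3ccc4c(c3)C=CC(C)(C)O4)O2)OCCO1
F3 | step 10 | (S)-2-(2,2-dimethyl-2H-chromen-6-yl)-5-iodo-6-(6-methyl-2-oxohept-5-en-1-yl)-2,3-dihydro-4H-pyran-4-one | CC(C)=CCCC(=O)CC1=C(I)C(=O)C[C@@H](c2ccc3c(c2)C=CC(C)(C)O3)O1
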